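(The numbers in the tables are calculated with made-up constants, and the scatter is random.)

We want one ratio from these flasks: G made against L lost another way, taken as a ratio of two rates so that time drops out.

| setting | Saturday's | Monday's | violet | ochre | green |
|---|---|---|---|---|---|
| L | 23 mM (fed, over 4.0 min) | 51 mM (fed, over 4.0 min) | 34 mM (fed, over 4.0 min) | 34 mM (fed, over 8.0 min) | 34 mM (fed, over 15 min) |
| Z | 1 equiv | 1 equiv | 1.00 equiv | 1.00 equiv | 1.00 equiv |
| remark | run made earlier | run made earlier |  |  |  |
| time |  |  | 1.0 h | 1.0 h | 1.0 h |

| run | time / min | G / % | L / % |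
|---|---|---|---|
| Saturday's | 2.50 | 2.0 | 41.1 |
| Saturday's | 8.00 | 4.7 | 12.5 |
| Saturday's | 15.0 | 4.5 | 0.2 |
| Saturday's | 20.0 | 5.2 | 0.1 |
| Saturday's | 30.0 | 4.9 | 0 |
| Saturday's | 40.0 | 4.8 | 0 |
| Saturday's | 50.0 | 4.9 | 0 |
| Monday's | 4.00 | 5.3 | 50.8 |
| Monday's | 6.00 | 8.8 | 23.7 |
| Monday's | 8.00 | 9.3 | 11.4 |
| Monday's | 15.0 | 9.9 | 0.5 |
| Monday's | 20.0 | 10.7 | 0 |
| Monday's | 30.0 | 10.9 | 0 |
| Monday's | 50.0 | 10.5 | 0.2 |

(readings scatter by 0.5 percentage points)

- "hardly changes" means that all values lie within two and a half points (for a concentration: within two and a half percent of the largest)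
- percentages count the whole charge, also what has not yet gone in

1. amount of G at the end, in percent of the L charged for violet, ochre, green, in this order
2. how that number moves from the first to the last of them (hardly changes / falls all the way / rises all the way / falls, then rises / rises, then falls)

1. L's main loss is first order. At 8.00 min, Saturday's run holds L 12.5% and Monday's 11.4%, although Monday's charge is twice Saturday's. Monday's fall from 23.7% to 11.4% reads as 0.366 min⁻¹.

2. G behaves differently. Its last readings are 4.9% on Saturday and 10.5% on Monday, a factor of 2.14 for a factor of 2.22 in charge. So G's step has a second partner that scales with the charge, either L or Z.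

3. We try to tell them apart by the last L of Monday's run. From 8.00 min to 50.0 min, G gains 1.2 percentage points while L falls from 11.4% to 0.2%, a share of 10.7% against 10.5% for the whole of Monday's run. With L as partner, G's share of each bit of L lost moves with L in the flask, so this last L, at 11.4% or less against 50.8% at 4.00 min, should give a share well below the whole run's. But that gain is a difference of two readings, each with a scatter of 0.5 points, and Saturday's gain over the same stretch, 0.2 points, tells neither way. So the readings lean to Z without proving it, and we go on with Z. We also assume the main loss spends no Z. Z then stays near its charge, and L + Z looks pseudo-first-order.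

4. Monday's last reading gives 2.30 M⁻¹. This is the branching constant, a selectivity factor: G made for each L lost another way, divided by the concentration of Z. Saturday's reading gives 2.24 M⁻¹, at a different charge.

5. At 34 mM the ratio is 0.0782, so our own figure for G is 7.25%. With Z as partner, L cancels from the ratio, so on that choice the feed changes when L is present and leaves the split alone, and we give this figure for violet, ochre and green alike.

6. The forecast says 7.2%, 7.2%, 7.2%, hardly changes: “The yield then doesn't depend on feed time”. Our figure stands slightly above it.

The flasks give 7.47%, 7.45% and 7.40%, which hardly changes.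

    Q ⇌ D (K = 0.340, k = 0.0103 min⁻¹)
    2 Z → J (k = 0.0305 M⁻¹ min⁻¹)
    Z + E ⇌ Q (K = 330 M⁻¹, k = 0.177 M⁻¹ min⁻¹)
    L → X (k = 0.337 min⁻¹)
    L + Z → G (k = 0.870 M⁻¹ min⁻¹)
    L + Z → E (k = 0.248 M⁻¹ min⁻¹)

Violet and green both end with X at 90.4% and 90.5%, and Z at 81% in violet. Green can be tested while L is still present, at the end of its feed, with L at 17.9%. X then stands at 74.2%, and multiplying by the ratio 0.0782 gives G 5.80%. Green holds G 6.14% at 15 min.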